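**Retrosynthetic overview**
- Numbering and shape: ring A is C1 (quaternary, CH3), C2 (O-angeloyl), C3, C4 (C(OH)-iPr), C5 (fusion CH). Ring B is C5, C6 (O-aroyl), C7, C8(CH3)=C9, C10, C1. The rings are cis-fused: C2–O, C4–OH, C5–C6 and C1–C10 lie on one face of ring A (the upper face), and C1–CH3, C5–H and iPr lie on the other.
- Feature used: C1–C6, the C1 methyl and the C4 hydroxy-isopropyl unit are the ten carbons of (R)-terpinen-4-ol, and its carbinol carbon is C4 in the configuration of the target. Only the C1=C6 alkene has to be cut and C5 bonded to C1; this shrinks the six-membered ring to ring A and expels C6 as a formyl group.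
- Disconnections: C2 angelate (last); ring B at C8=C9 (ring-closing metathesis); C9=CH2 (Wittig on a C2–O/C9 lactol); C6–O aroate; C6–C7 (methallyl addition to the C6 aldehyde, guided by C4–OH); C1–C10 (radical closure from a bromoacetal on C2–O onto the enal); C1=C5 (aldol condensation after ozonolysis).
- Ring order: ring A (step 6), a temporary oxolane C1–C2–O–C9–C10 (step 9, opened in step 14), ring B (step 15).

Key step: step 6

Remark 1: the acetal or lactol carbon C9 in 12, 13, 14, 16, 18 and 19 is carried as an epimer mixture because it becomes sp2 in step 14.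
Remark 2: commercial (−)-(R)-terpinen-4-ol is taken as enantiopure; any (S)-enantiomer present would emerge from the reagent-controlled step 4 as the separable trans-2,4 diastereomer.

**Step 1**
Reactants: 1 (R)-terpinen-4-ol
Product: 2 (R)-triethyl[(1-isopropyl-4-methylcyclohex-3-en-1-yl)oxy]silane
Conditions: Et3SiOTf, 2,6-lutidine, CH2Cl2, 0 °C
Reagents that add atoms: triethylsilyl trifluoromethanesulfonate, CC[Si](CC)(CC)OS(=O)(=O)C(F)(F)F
Why: Silylation of a tertiary alcohol with a silyl triflate and a hindered pyridine base is standard, leaves C4 untouched and turns O4 into a non-acidic, non-coordinating and bulky group for steps 2 to 9.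

**Step 2**
Reactants: 2 (R)-triethyl[(1-isopropyl-4-methylcyclohex-3-en-1-yl)oxy]silane
Product: 3 (5S)-5-isopropyl-2-methyl-5-(triethylsilyloxy)cyclohex-2-en-1-ol (epimers at the new carbinol C2)
Conditions: SeO2 (0.5 equiv), t-BuOOH (decane solution, 2 equiv), CH2Cl2, 0 °C to rt
Reagents that add atoms: selenium dioxide, O=[Se]=O; tert-butyl hydroperoxide, CC(C)(C)OO
Why: Catalytic SeO2 allylic oxidation (ene reaction followed by [2,3]-sigmatropic shift) functionalises the more substituted alkene terminus and there prefers the ring CH2 (C2) to the CH3 group, while C5H2 on the less substituted terminus is not touched; the C2 epimer mixture and any enone 4 already formed are converged in step 3.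

**Step 3**
Reactants: 3 (5S)-5-isopropyl-2-methyl-5-(triethylsilyloxy)cyclohex-2-en-1-ol
Product: 4 (S)-5-isopropyl-2-methyl-5-(triethylsilyloxy)cyclohex-2-en-1-one
Conditions: Dess–Martin periodinane, CH2Cl2, 0 °C to rt
Reagents that add atoms: none
Why: Dess–Martin oxidation of the secondary allylic alcohol runs under nearly neutral conditions, so the β-silyloxy enone should form without the acid- or base-induced elimination that would end in aromatisation to carvacrol.

**Step 4**
Reactants: 4 (S)-5-isopropyl-2-methyl-5-(triethylsilyloxy)cyclohex-2-en-1-one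
Product: 5 (1S,5S)-5-isopropyl-2-methyl-5-(triethylsilyloxy)cyclohex-2-en-1-ol (C2–OH cis to C4–O)
Conditions: (R)-2-methyl-CBS-oxazaborolidine (0.2 equiv), BH3·SMe2, THF, −30 °C; MeOH
Reagents that add atoms: none
Why: Corey–Bakshi–Shibata reduction under reagent control, in which the methyl-bearing alkenyl flank (C1) acts as the large and C3H2 as the small group, so that the (R)-catalyst sets C2 as S, cis to C4–O, which is also the outcome of hydride attack anti to the axial C4 silyloxy group (matched case); a chelate between C4–O and the ring carbonyl is not relied on because the 1,3-related oxygens of a cyclohexenone are too far apart to share one boron atom.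

**Step 5**
Reactants: 5 (1S,5S)-5-isopropyl-2-methyl-5-(triethylsilyloxy)cyclohex-2-en-1-ol
Product: 6 (1S,5S)-5-isopropyl-2-methyl-1,5-bis(triethylsilyloxy)cyclohex-2-ene (bis-silylated p-menth-1-ene-4,6-diol)
Conditions: Et3SiCl, imidazole, DMF, 0 °C to rt
Reagents that add atoms: chlorotriethylsilane, CC[Si](Cl)(CC)CC
Why: Imidazole-promoted silylation of the secondary allylic alcohol gives a silyl ether that survives ozone and the amine salt but is far more accessible than the tertiary one, which allows its selective removal in step 7.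

**Step 6**
Reactants: 6 (1S,5S)-5-isopropyl-2-methyl-1,5-bis(triethylsilyloxy)cyclohex-2-ene
Product: 9 (3S,5S)-5-isopropyl-2-methyl-3,5-bis(triethylsilyloxy)cyclopent-1-ene-1-carbaldehyde, via secondary ozonide 7 (not isolated), via keto aldehyde 8 (not isolated)
Conditions: O3, CH2Cl2, −78 °C; Me2S, −78 °C to rt; then piperidine (0.3 equiv), AcOH (0.3 equiv), 4 Å MS, same flask, rt to 40 °C
Reagents that add atoms: ozone, [O-][O+]=O
Why: Ozone adds to the only C=C bond and the Criegee sequence gives 1,2,4-trioxolane 7, which Me2S reduces to keto aldehyde 8 with C2 and C4 untouched. Piperidinium acetate then converts the unhindered C6 aldehyde into its enamine, whose carbon C5 attacks the C1 methyl ketone, and loss of water from the aldol gives the tetrasubstituted enal 9; the closest known reaction type is the one-flask ozonolysis and amine-salt aldol condensation that contracts 1-methylcyclohexenes of the limonene family to 2-methylcyclopent-1-enecarbaldehydes. Ring A (C1 to C5) closes in the 5-(enolexo)-exo-trig mode, assisted by the gem-disubstitution at C4 (Thorpe–Ingold effect). No stereocentre is created, and C2 (S) and C4 are carried over from 6. The step needs regioselectivity among three aldol modes: the amine condenses with the aldehyde far faster than with the α-silyloxy ketone, so only C5 becomes nucleophilic, whereas attack of C2 on C6 would build a quaternary carbon, cannot dehydrate into conjugation and therefore reverts, and attack of the ketone CH3 on C6 would need a seven-membered ring. It also needs the β-silyloxy group at C4 and the configuration at C2 to survive, which the buffered medium secures because it holds no free enolate and so keeps E1cB loss of Et3SiO from C4 and enolisation at C2 slower than the ring closure.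

**Step 7**
Reactants: 9 (3S,5S)-5-isopropyl-2-methyl-3,5-bis(triethylsilyloxy)cyclopent-1-ene-1-carbaldehyde
Product: 10 (3S,5S)-3-hydroxy-5-isopropyl-2-methyl-5-(triethylsilyloxy)cyclopent-1-ene-1-carbaldehyde
Conditions: AcOH–THF–H2O (3:1:1), 0 °C to rt
Reagents that add atoms: none
Why: Acid-catalysed solvolysis of silyl ethers is governed by steric access to silicon, so the secondary C2–OSiEt3 group should be cleaved while the tertiary C4–OSiEt3 group, flanked by isopropyl and the substituted alkene, stays, and the formyl-deactivated allylic C2–O bond does not ionise.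

**Step 8**
Reactants: 10 (3S,5S)-3-hydroxy-5-isopropyl-2-methyl-5-(triethylsilyloxy)cyclopent-1-ene-1-carbaldehyde; 11 ethyl vinyl ether
Product: 12 (3S,5S)-3-(2-bromo-1-ethoxyethoxy)-5-isopropyl-2-methyl-5-(triethylsilyloxy)cyclopent-1-ene-1-carbaldehyde
Conditions: NBS, 11, CH2Cl2, −40 to 0 °C
Reagents that add atoms: ethyl vinyl ether (11), C=COCC; N-bromosuccinimide, O=C1CCC(=O)N1Br
Why: Bromoacetalisation (haloetherification of the electron-rich vinyl ether and capture of the oxocarbenium ion by C2–OH) builds the Ueno–Stork precursor, the enal alkene being too electron-poor to react with NBS.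

**Step 9**
Reactants: 12 (3S,5S)-3-(2-bromo-1-ethoxyethoxy)-5-isopropyl-2-methyl-5-(triethylsilyloxy)cyclopent-1-ene-1-carbaldehyde
Product: 13 (3aR,4S,5S,6aS)-2-ethoxy-5-isopropyl-3a-methyl-5-(triethylsilyloxy)hexahydro-2H-cyclopenta[b]furan-4-carbaldehyde (C10 and CHO on the upper face, C1–CH3 and C5–H on the lower face)
Conditions: (Me3Si)3SiH, Et3B (0.2 equiv), air, toluene (0.01 M), 0 °C to rt
Reagents that add atoms: none
Why: Ueno–Stork radical cyclisation, in which the nucleophilic primary radical C10 adds 5-exo-trig to the β-carbon C1 of the enal (polarity matched) and the short tether from C2–O permits only a cis-fused oxolane, so C10 enters on the upper face and sets C1 (R), after which the C5 radical, which unlike an enolate does not expel the β-silyloxy group, should take hydrogen from the bulky silane on the lower face because the C4–OSiEt3 group (turned over the ring, anti to isopropyl) and the new oxolane cover the upper face, leaving CHO cis to C10.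

**Step 10**
Reactants: 13 (3aR,4S,5S,6aS)-2-ethoxy-5-isopropyl-3a-methyl-5-(triethylsilyloxy)hexahydro-2H-cyclopenta[b]furan-4-carbaldehyde
Product: 14 (3aR,4S,5S,6aS)-2-ethoxy-5-hydroxy-5-isopropyl-3a-methylhexahydro-2H-cyclopenta[b]furan-4-carbaldehyde
Conditions: Bu4NF, AcOH (1:1), THF, 0 °C
Reagents that add atoms: none
Why: Fluoride-induced desilylation buffered with acetic acid frees C4–OH in an essentially neutral medium, which spares the mixed acetal and avoids enolisation at C5, retro-aldol cleavage and dehydration of the β-hydroxy aldehyde.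

**Step 11**
Reactants: 14 (3aR,4S,5S,6aS)-2-ethoxy-5-hydroxy-5-isopropyl-3a-methylhexahydro-2H-cyclopenta[b]furan-4-carbaldehyde; 15 2-methylallylmagnesium chloride
Product: 16 (3aR,4R,5S,6aS)-2-ethoxy-4-[(1R)-1-hydroxy-3-methylbut-3-en-1-yl]-5-isopropyl-3a-methylhexahydro-2H-cyclopenta[b]furan-5-ol
Conditions: 15 (0.5 M in THF, 3 equiv), CH2Cl2, −78 °C; sat. aq NH4Cl
Reagents that add atoms: 2-methylallylmagnesium chloride (15), C=C(C)C[Mg]Cl
Why: Chelation-controlled (Cram-chelate type) Grignard 1,2-addition, in which the C4–OH hydrogen bond and, after deprotonation by the first equivalent, the C4–O–Mg chelate hold the aldehyde oxygen syn to O4 in a six-membered ring cis-fused to ring A, so that one face of C6 looks onto the crowded upper face of ring A (C10, oxolane) and the other lies next to C5–H, and the methallyl group enters past C5–H and sets C6 as R, the very fast addition at −78 °C outrunning enolisation and retro-aldol cleavage.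

**Step 12**
Reactants: 16 (3aR,4R,5S,6aS)-2-ethoxy-4-[(1R)-1-hydroxy-3-methylbut-3-en-1-yl]-5-isopropyl-3a-methylhexahydro-2H-cyclopenta[b]furan-5-ol; 17 3,4,5-trimethoxybenzoyl chloride
Product: 18 (1R)-1-[(3aR,4R,5S,6aS)-2-ethoxy-5-hydroxy-5-isopropyl-3a-methylhexahydro-2H-cyclopenta[b]furan-4-yl]-3-methylbut-3-en-1-yl 3,4,5-trimethoxybenzoate
Conditions: 17, Et3N, DMAP (0.2 equiv), CH2Cl2, rt to 40 °C
Reagents that add atoms: 3,4,5-trimethoxybenzoyl chloride (17), COc1cc(C(=O)Cl)cc(OC)c1OC
Why: DMAP-catalysed acylation takes the secondary C6–OH and leaves the hindered tertiary C4–OH, and because C2–O is still locked in the acetal the aroyl group can only go to O6, which settles the differentiation of the two ester positions.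

**Step 13**
Reactants: 18 (1R)-1-[(3aR,4R,5S,6aS)-2-ethoxy-5-hydroxy-5-isopropyl-3a-methylhexahydro-2H-cyclopenta[b]furan-4-yl]-3-methylbut-3-en-1-yl 3,4,5-trimethoxybenzoate
Product: 19 (1R)-1-[(3aR,4R,5S,6aS)-2,5-dihydroxy-5-isopropyl-3a-methylhexahydro-2H-cyclopenta[b]furan-4-yl]-3-methylbut-3-en-1-yl 3,4,5-trimethoxybenzoate (lactol)
Conditions: 1 M aq HCl, THF, rt
Reagents that add atoms: water, O
Why: Acid-catalysed acetal hydrolysis through the cyclic oxocarbenium ion exchanges OEt for OH under conditions that the aroate, the tertiary alcohol and the 1,1-disubstituted alkene tolerate, and capture of C9 by O4 is not expected because it would need a strained dioxanoradamantane cage.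

**Step 14**
Reactants: 19 (1R)-1-[(3aR,4R,5S,6aS)-2,5-dihydroxy-5-isopropyl-3a-methylhexahydro-2H-cyclopenta[b]furan-4-yl]-3-methylbut-3-en-1-yl 3,4,5-trimethoxybenzoate
Product: 20 (1R)-1-[(1R,2R,3S,5S)-2-allyl-3,5-dihydroxy-5-isopropyl-2-methylcyclopentyl]-3-methylbut-3-en-1-yl 3,4,5-trimethoxybenzoate
Conditions: Ph3PCH3Br, KOt-Bu (slight deficit), THF, 0 °C; then 19, 0 °C to rt
Reagents that add atoms: methyltriphenylphosphonium bromide, C[P+](c1ccccc1)(c1ccccc1)c1ccccc1.[Br-]
Why: Wittig methylenation of the lactol through its open hydroxy aldehyde tautomer turns C9 into a vinyl carbon and releases C2–OH, and the hindered, electron-rich aroate should resist the ylide when no excess alkoxide base is present.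

**Step 15**
Reactants: 20 (1R)-1-[(1R,2R,3S,5S)-2-allyl-3,5-dihydroxy-5-isopropyl-2-methylcyclopentyl]-3-methylbut-3-en-1-yl 3,4,5-trimethoxybenzoate
Product: 21 (1R,2S,4S,5R,6R)-2,4-dihydroxydauc-8-en-6-yl 3,4,5-trimethoxybenzoate (cis-fused hydroazulene)
Conditions: second-generation Grubbs catalyst RuCl2(=CHPh)(PCy3)(H2IMes) (5 mol %), CH2Cl2 (2 mM), 40 °C
Reagents that add atoms: none
Why: Ring-closing metathesis starts at the monosubstituted C9 alkene and closes onto the 1,1-disubstituted C8 alkene to give the trisubstituted C8=C9 bond of seven-membered ring B, favoured by the cis placement of both arms on C1 and C5 and driven by loss of ethene, with the ring size fixing the alkene geometry.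

**Step 16**
Reactants: 21 (1R,2S,4S,5R,6R)-2,4-dihydroxydauc-8-en-6-yl 3,4,5-trimethoxybenzoate; 22 angelic acid
Product: 24 (1R,2S,4S,5R,6R)-2-angeloyloxy-4-hydroxy-6-(3,4,5-trimethoxybenzoyloxy)dauc-8-ene (target CNP0112256.1), via mixed anhydride 23 (not isolated)
Conditions: 22, 2,4,6-trichlorobenzoyl chloride, Et3N, toluene, rt; then 21, 80 °C
Reagents that add atoms: angelic acid (22), C/C=C(/C)C(=O)O
Why: Yamaguchi-type mixed anhydride esterification run without a nucleophilic catalyst acylates the secondary C2–OH with retention of the Z geometry (nucleophilic catalysts promote angelate to tiglate isomerisation), while the tertiary C4–OH stays free.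

**Compound list**
1 | (R)-terpinen-4-ol | CC1=CC[C@@](O)(C(C)C)CC1 | starting material
2 | (R)-triethyl[(1-isopropyl-4-methylcyclohex-3-en-1-yl)oxy]silane | CC1=CC[C@@](O[Si](CC)(CC)CC)(C(C)C)CC1 | intermediate
3 | (5S)-5-isopropyl-2-methyl-5-(triethylsilyloxy)cyclohex-2-en-1-ol, carbinol epimers | CC1=CC[C@@](O[Si](CC)(CC)CC)(C(C)C)CC1O | intermediate
4 | (S)-5-isopropyl-2-methyl-5-(triethylsilyloxy)cyclohex-2-en-1-one | CC1=CC[C@@](O[Si](CC)(CC)CC)(C(C)C)CC1=O | intermediate
5 | (1S,5S)-5-isopropyl-2-methyl-5-(triethylsilyloxy)cyclohex-2-en-1-ol | CC1=CC[C@@](O[Si](CC)(CC)CC)(C(C)C)C[C@@H]1O | intermediate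
6 | (1S,5S)-5-isopropyl-2-methyl-1,5-bis(triethylsilyloxy)cyclohex-2-ene | CC1=CC[C@@](O[Si](CC)(CC)CC)(C(C)C)C[C@@H]1O[Si](CC)(CC)CC | intermediate
7 | secondary ozonide (1,2,4-trioxolane across C1 and C6) of 6 | CC12OOC(O1)C[C@@](O[Si](CC)(CC)CC)(C(C)C)C[C@@H]2O[Si](CC)(CC)CC | intermediate
8 | (3R,5S)-3-isopropyl-6-oxo-3,5-bis(triethylsilyloxy)heptanal | CC(=O)[C@@H](O[Si](CC)(CC)CC)C[C@](O[Si](CC)(CC)CC)(C(C)C)CC=O | intermediate
9 | (3S,5S)-5-isopropyl-2-methyl-3,5-bis(triethylsilyloxy)cyclopent-1-ene-1-carbaldehyde | O=CC1=C(C)[C@@H](O[Si](CC)(CC)CC)C[C@]1(O[Si](CC)(CC)CC)C(C)C | intermediate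
10 | (3S,5S)-3-hydroxy-5-isopropyl-2-methyl-5-(triethylsilyloxy)cyclopent-1-ene-1-carbaldehyde | O=CC1=C(C)[C@@H](O)C[C@]1(O[Si](CC)(CC)CC)C(C)C | intermediate
11 | ethyl vinyl ether | C=COCC | starting material
12 | (3S,5S)-3-(2-bromo-1-ethoxyethoxy)-5-isopropyl-2-methyl-5-(triethylsilyloxy)cyclopent-1-ene-1-carbaldehyde | O=CC1=C(C)[C@@H](OC(CBr)OCC)C[C@]1(O[Si](CC)(CC)CC)C(C)C | intermediate
13 | (3aR,4S,5S,6aS)-2-ethoxy-5-isopropyl-3a-methyl-5-(triethylsilyloxy)hexahydro-2H-cyclopenta[b]furan-4-carbaldehyde | CCOC1O[C@H]2C[C@](O[Si](CC)(CC)CC)(C(C)C)[C@@H](C=O)[C@@]2(C)C1 | intermediate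
14 | (3aR,4S,5S,6aS)-2-ethoxy-5-hydroxy-5-isopropyl-3a-methylhexahydro-2H-cyclopenta[b]furan-4-carbaldehyde | CCOC1O[C@H]2C[C@](O)(C(C)C)[C@@H](C=O)[C@@]2(C)C1 | intermediate
15 | 2-methylallylmagnesium chloride | C=C(C)C[Mg]Cl | starting material
16 | (3aR,4R,5S,6aS)-2-ethoxy-4-[(1R)-1-hydroxy-3-methylbut-3-en-1-yl]-5-isopropyl-3a-methylhexahydro-2H-cyclopenta[b]furan-5-ol | CCOC1O[C@H]2C[C@](O)(C(C)C)[C@@H]([C@H](O)CC(C)=C)[C@@]2(C)C1 | intermediate
17 | 3,4,5-trimethoxybenzoyl chloride | COc1cc(C(=O)Cl)cc(OC)c1OC | starting material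
18 | C6 3,4,5-trimethoxybenzoate of 16 | CCOC1O[C@H]2C[C@](O)(C(C)C)[C@@H]([C@H](OC(=O)c3cc(OC)c(OC)c(OC)c3)CC(C)=C)[C@@]2(C)C1 | intermediate
19 | lactol from 18 (OH in place of OEt at C9) | OC1O[C@H]2C[C@](O)(C(C)C)[C@@H]([C@H](OC(=O)c3cc(OC)c(OC)c(OC)c3)CC(C)=C)[C@@]2(C)C1 | intermediate
20 | (1R)-1-[(1R,2R,3S,5S)-2-allyl-3,5-dihydroxy-5-isopropyl-2-methylcyclopentyl]-3-methylbut-3-en-1-yl 3,4,5-trimethoxybenzoate | O[C@H]1C[C@](O)(C(C)C)[C@@H]([C@H](OC(=O)c2cc(OC)c(OC)c(OC)c2)CC(C)=C)[C@@]1(C)CC=C | intermediate
21 | (1R,2S,4S,5R,6R)-2,4-dihydroxydauc-8-en-6-yl 3,4,5-trimethoxybenzoate | O[C@H]1C[C@](O)(C(C)C)[C@H]2[C@H](OC(=O)c3cc(OC)c(OC)c(OC)c3)CC(C)=CC[C@@]12C | intermediate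
22 | angelic acid, (Z)-2-methylbut-2-enoic acid | C/C=C(/C)C(=O)O | starting material
23 | angelic 2,4,6-trichlorobenzoic anhydride | C/C=C(/C)C(=O)OC(=O)c1c(Cl)cc(Cl)cc1Cl | intermediate
24 | CNP0112256.1 | C/C=C(/C)C(=O)O[C@H]1C[C@](O)(C(C)C)[C@H]2[C@H](OC(=O)c3cc(OC)c(OC)c(OC)c3)CC(C)=CC[C@@]12C | target

Total step count: 16. Longest linear sequence: 16 steps (1 to 24).

**Steps most likely to fail**

**Step 6.** Closure onto the hindered α-silyloxy ketone, and above all dehydration of the crowded tertiary aldol, may be slow. β-Elimination of the C4 silyloxy group from the aldehyde enamine, or enolisation at C2, could then take over during prolonged warming with the amine salt. The fallback separates bond formation from dehydration: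
- It sets out from 6. The ozonolysis is worked up with Me2S and keto aldehyde 8 is isolated.
- An enamine-catalysed 5-enolexo aldol addition with (S)-proline in DMSO at room temperature is stopped at the β-hydroxy aldehyde F1.
- The tertiary C1–OH of F1 is then removed without any amine by Martin sulfurane Ph2S[OC(CF3)2Ph]2 in CH2Cl2 at 0 °C. Under these conditions the activated C1–O is the only good leaving group and C5–H is the most acidic β-hydrogen.
- This comes back to the route at 9.

**Step 9.** Hydrogen transfer to the primary radical may precede the attack at the fully substituted C1. More probably, the hydrogen transfer to the planar C5 radical may show poor facial selectivity, because both faces are flanked by fully substituted carbons. The fallback sets C5 under thermodynamic instead of kinetic control: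
- It sets out from 13, obtained together with the C5-epimeric silyloxy aldehyde F2.
- The mixture is desilylated as in step 10 to 14 and the C5-epimeric hydroxy aldehyde F3.
- The pair is equilibrated with Et3N in CH2Cl2 at room temperature. In 14 the formyl group is trans to isopropyl and C1–CH3 and hydrogen-bonded to the cis C4–OH. In F3 it sits between isopropyl and methyl.
- Hydroxide is a much poorer leaving group than a silanolate, so enolisation should not be followed by elimination.
- The equilibration comes back to the route at 14.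

**Step 11.** Allylic Grignard reagents react at almost every encounter, so part of the addition may run through an open Felkin–Anh type conformer with the aldehyde oxygen turned away from O4. That erodes the facial selectivity at C6. The fallback sets C6 by hydride addition to a ketone under reagent control, with O4 kept silylated:
- It sets out from 13. Addition of 15 without regard to selectivity gives the silylated homoallylic alcohol F4.
- Dess–Martin oxidation gives the β,γ-unsaturated ketone F5.
- Corey–Bakshi–Shibata reduction with (S)-2-methyl-CBS-oxazaborolidine and BH3·SMe2 gives the (6R)-alcohol F6. Here C5 is the large and C7H2 the small flank, matched with Felkin–Anh attack anti to C4.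
- Bu4NF and AcOH in THF then remove the silyl group, and the sequence comes back to the route at 16.

**Further compounds**
F1 | step 6 | 2-hydroxy-5-isopropyl-2-methyl-3,5-bis(triethylsilyloxy)cyclopentane-1-carbaldehyde (aldol, C1 and C5 undefined) | O=CC1C(C)(O)[C@@H](O[Si](CC)(CC)CC)C[C@]1(O[Si](CC)(CC)CC)C(C)C
F2 | step 9 | C5 epimer of 13 (CHO on the lower face) | CCOC1O[C@H]2C[C@](O[Si](CC)(CC)CC)(C(C)C)[C@H](C=O)[C@@]2(C)C1
F3 | step 9 | C5 epimer of 14 (CHO on the lower face) | CCOC1O[C@H]2C[C@](O)(C(C)C)[C@H](C=O)[C@@]2(C)C1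
F4 | step 11 | methallyl carbinol from 13, C4–OSiEt3 kept, C6 epimers | CCOC1O[C@H]2C[C@](O[Si](CC)(CC)CC)(C(C)C)[C@@H](C(O)CC(C)=C)[C@@]2(C)C1
F5 | step 11 | C6 ketone from F4 | CCOC1O[C@H]2C[C@](O[Si](CC)(CC)CC)(C(C)C)[C@@H](C(=O)CC(C)=C)[C@@]2(C)C1
F6 | step 11 | (6R)-alcohol from F5, C4–OSiEt3 kept | CCOC1O[C@H]2C[C@](O[Si](CC)(CC)CC)(C(C)C)[C@@H]([C@H](O)CC(C)=C)[C@@]2(C)C1
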